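**Retrosynthetic overview**

1. The β-hydroxy ketone is unmasked last, by N–O reduction and imine hydrolysis of a spiro-2-isoxazoline enone. The isoxazoline keeps the aromatisation-prone aldol unit protected until the end.
2. The enone comes from a trans β-iodo spiro-isoxazoline ketal by loss of HI, ketal hydrolysis and alkene conjugation, so the iodine carries the enone oxidation level.
3. The iodide comes from an achiral 2,5-dihydroarene ketoxime by catalytic enantioselective 5-exo iodo-spirocyclisation. This step makes the C5–O bond and sets the only stereocentre that survives.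
4. The oxime comes from a β,γ-unsaturated ketone, made by acylating the dianion of a dihydroaryl acetic acid ketal with linoleoyl chloride, then decarboxylation.
5. That acid comes from Birch reduction of 3-methoxyphenylacetic acid. Ring order: the carbocycle is the former arene (step 1), then the dioxolane (step 1, temporary), then the isoxazoline (step 4, temporary).

Assumption: the target stereocentre is (S) as read from the SMILES. The facial sense of the catalyst in step 4 is not predictable; if the first run gives the antipode, the pseudo-enantiomeric quinidine-derived urea, (9R)-6′-methoxycinchonan-9-yl, is used instead.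

**Route**

Step 1
Reactants: 1 3-methoxyphenylacetic acid
Product: 3 2-(1,4-dioxaspiro[4.5]dec-7-en-7-yl)acetic acid, via dienol ether acid 2 (not isolated)
Conditions: Li, NH3(l), t-BuOH, THF, −78 °C; NH4Cl; then HOCH2CH2OH, pyridinium p-toluenesulfonate (cat.), CH2Cl2, 0 °C to rt
Reagents that add atoms: ethylene glycol, OCCO
Why: Birch reduction of a 3-alkylanisole leaves both substituents on the remaining double bonds (the carboxylate is inert), and acid-catalysed exchange of the methyl enol ether with the diol gives the dioxolane without moving the trisubstituted alkene; no stereocentre is formed.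

Step 2
Reactants: 3 2-(1,4-dioxaspiro[4.5]dec-7-en-7-yl)acetic acid; 4 (9Z,12Z)-octadeca-9,12-dienoyl chloride (linoleoyl chloride)
Product: 6 (10Z,13Z)-1-(1,4-dioxaspiro[4.5]dec-7-en-7-yl)nonadeca-10,13-dien-2-one, via beta-keto acid 5 (not isolated)
Conditions: 3 (2 equiv), LiN(i-Pr)2 (4 equiv), THF, −78 to 0 °C; 4 (1 equiv), −78 °C; aq. HCl to pH 4, 30 °C
Reagents that add atoms: none
Why: C-acylation of a carboxylic acid dianion (enediolate) at the α-carbon followed by β-keto acid decarboxylation gives the β,γ-unsaturated ketone by kinetic α-protonation of the enol; the second equivalent of dianion absorbs the acidic proton of the product, the skipped diene is untouched at −78 °C, and no stereocentre is formed.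

Step 3
Reactants: 6 (10Z,13Z)-1-(1,4-dioxaspiro[4.5]dec-7-en-7-yl)nonadeca-10,13-dien-2-one
Product: 7 (10Z,13Z)-1-(1,4-dioxaspiro[4.5]dec-7-en-7-yl)nonadeca-10,13-dien-2-one oxime (E/Z mixture at C=N)
Conditions: NH2OH·HCl, NaOAc, EtOH/H2O, rt
Reagents that add atoms: hydroxylamine hydrochloride, Cl.NO
Why: Oxime condensation at the only ketone, under buffered conditions that leave the dioxolane and the β,γ-alkene in place; no stereocentre is formed.

Step 4
Reactants: 7 (10Z,13Z)-1-(1,4-dioxaspiro[4.5]dec-7-en-7-yl)nonadeca-10,13-dien-2-one oxime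
Product: 8 (5S,10S)-7,7-(ethylenedioxy)-3-[(8Z,11Z)-heptadeca-8,11-dien-1-yl]-10-iodo-1-oxa-2-azaspiro[4.5]dec-2-ene (I on C10 trans to O1 on the spiro carbon C5)
Conditions: N-iodosuccinimide (1.2 equiv), I2 (5 mol %), 1-[3,5-bis(trifluoromethyl)phenyl]-3-[(8α,9S)-6′-methoxycinchonan-9-yl]urea (10 mol %), toluene, −40 °C, dark
Reagents that add atoms: N-iodosuccinimide, O=C1CCC(=O)N1I
Why: Proposed new method: the urea N–H bonds activate N-iodosuccinimide and the quinuclidine nitrogen hydrogen-bonds the oxime OH, so the iodonium ion formed reversibly on the electron-rich trisubstituted ring alkene is opened on one enantiotopic face by 5-exo anti attack of the oxime oxygen at the tertiary carbon (Markovnikov), which sets C5 as S under catalyst control and C10 as S by anti addition, while the chain cis-alkenes carry no internal nucleophile and only form iodonium ions reversibly; the closest known reaction type is the catalytic enantioselective iodoetherification of β,γ-unsaturated ketoximes with 1,1-disubstituted alkenes to 5,5-disubstituted 2-isoxazolines, here extended to an endocyclic alkene (spirocyclisation).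

Step 5
Reactants: 8 (5S,10S)-7,7-(ethylenedioxy)-3-[(8Z,11Z)-heptadeca-8,11-dien-1-yl]-10-iodo-1-oxa-2-azaspiro[4.5]dec-2-ene
Product: 9 (5S)-7,7-(ethylenedioxy)-3-[(8Z,11Z)-heptadeca-8,11-dien-1-yl]-1-oxa-2-azaspiro[4.5]deca-2,9-diene
Conditions: DBU, toluene, 90 °C
Reagents that add atoms: none
Why: E2 dehydroiodination can only go toward C9 because C5 is quaternary, so the anti-periplanar elimination gives the C9=C10 alkene alone; C5 is not touched.

Step 6
Reactants: 9 (5S)-7,7-(ethylenedioxy)-3-[(8Z,11Z)-heptadeca-8,11-dien-1-yl]-1-oxa-2-azaspiro[4.5]deca-2,9-diene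
Product: 11 (5S)-3-[(8Z,11Z)-heptadeca-8,11-dien-1-yl]-1-oxa-2-azaspiro[4.5]deca-2,8-dien-7-one, via unconjugated enone 10 (not isolated)
Conditions: pyridinium p-toluenesulfonate, acetone/H2O, 50 °C; then Et3N (cat.), CH2Cl2, rt
Reagents that add atoms: water, O
Why: Mild acid ketal hydrolysis is followed by amine-catalysed β,γ to α,β enone isomerisation through the dienolate formed at the doubly activated C8; the isoxazoline is stable to both reagents and blocks dehydration to a phenol, and C5 is not touched.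

Step 7
Reactants: 11 (5S)-3-[(8Z,11Z)-heptadeca-8,11-dien-1-yl]-1-oxa-2-azaspiro[4.5]deca-2,8-dien-7-one
Product: 13 (5S)-5-hydroxy-5-[(10Z,13Z)-2-oxononadeca-10,13-dien-1-yl]cyclohex-2-en-1-one, via beta-hydroxy imine 12 (not isolated)
Conditions: Mo(CO)6, MeCN/H2O (15:1), 80 °C; chromatography on buffered silica
Reagents that add atoms: water, O
Why: Reductive N–O cleavage of a 2-isoxazoline with Mo(CO)6 and water gives the β-hydroxy imine, which hydrolyses in situ to the β-hydroxy ketone under near-neutral conditions that do not reduce alkenes; the C5–O bond is never broken, so the S configuration is retained.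

**Compound list**

1 | 3-methoxyphenylacetic acid | COc1cccc(CC(=O)O)c1 | starting material
2 | 2-(5-methoxycyclohexa-1,4-dien-1-yl)acetic acid | COC1=CCC=C(CC(=O)O)C1 | intermediate
3 | 2-(1,4-dioxaspiro[4.5]dec-7-en-7-yl)acetic acid | OC(=O)CC1=CCCC2(C1)OCCO2 | intermediate
4 | (9Z,12Z)-octadeca-9,12-dienoyl chloride | CCCCC/C=C\C/C=C\CCCCCCCC(Cl)=O | starting material
5 | (11Z,14Z)-2-(1,4-dioxaspiro[4.5]dec-7-en-7-yl)-3-oxoicosa-11,14-dienoic acid (racemic) | CCCCC/C=C\C/C=C\CCCCCCCC(=O)C(C(=O)O)C1=CCCC2(C1)OCCO2 | intermediate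
6 | (10Z,13Z)-1-(1,4-dioxaspiro[4.5]dec-7-en-7-yl)nonadeca-10,13-dien-2-one | CCCCC/C=C\C/C=C\CCCCCCCC(=O)CC1=CCCC2(C1)OCCO2 | intermediate
7 | (10Z,13Z)-1-(1,4-dioxaspiro[4.5]dec-7-en-7-yl)nonadeca-10,13-dien-2-one oxime | CCCCC/C=C\C/C=C\CCCCCCCC(=NO)CC1=CCCC2(C1)OCCO2 | intermediate
8 | (5S,10S)-7,7-(ethylenedioxy)-3-[(8Z,11Z)-heptadeca-8,11-dien-1-yl]-10-iodo-1-oxa-2-azaspiro[4.5]dec-2-ene | CCCCC/C=C\C/C=C\CCCCCCCC1=NO[C@]2(C1)[C@@H](I)CCC3(C2)OCCO3 | intermediate
9 | (5S)-7,7-(ethylenedioxy)-3-[(8Z,11Z)-heptadeca-8,11-dien-1-yl]-1-oxa-2-azaspiro[4.5]deca-2,9-diene | CCCCC/C=C\C/C=C\CCCCCCCC1=NO[C@]2(C1)C=CCC3(C2)OCCO3 | intermediate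
10 | (5S)-3-[(8Z,11Z)-heptadeca-8,11-dien-1-yl]-1-oxa-2-azaspiro[4.5]deca-2,9-dien-7-one | CCCCC/C=C\C/C=C\CCCCCCCC1=NO[C@]2(C1)C=CCC(=O)C2 | intermediate
11 | (5S)-3-[(8Z,11Z)-heptadeca-8,11-dien-1-yl]-1-oxa-2-azaspiro[4.5]deca-2,8-dien-7-one | CCCCC/C=C\C/C=C\CCCCCCCC1=NO[C@]2(C1)CC=CC(=O)C2 | intermediate
12 | (5S)-5-hydroxy-5-[(10Z,13Z)-2-iminononadeca-10,13-dien-1-yl]cyclohex-2-en-1-one | CCCCC/C=C\C/C=C\CCCCCCCC(=N)C[C@@]1(O)CC=CC(=O)C1 | intermediate
13 | (5S)-5-hydroxy-5-[(10Z,13Z)-2-oxononadeca-10,13-dien-1-yl]cyclohex-2-en-1-one | CCCCC/C=C\C/C=C\CCCCCCCC(=O)C[C@@]1(O)CC=CC(=O)C1 | target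

**Step count and risks**

Total: 7 steps, counting the telescoped Birch reduction and ketal exchange as one. Longest linear sequence: 7 steps, from 1 to 13; 4 enters at step 2.

Steps most likely to fail:

- **Step 4.** The enantioselectivity is untested on a ring alkene. Only the oxime isomer with OH syn to the ring CH2 can close, so the route relies on E/Z equilibration by the catalytic I2 and trace HI. The skipped diene must also stay out of the halogenation. Fallback: setting out from 7, uncatalysed iodocyclisation (I2, NaHCO3, CH2Cl2/H2O, 0 °C) gives the racemic trans iodide, that is 8 together with its enantiomer (5R,10R)-7,7-(ethylenedioxy)-3-[(8Z,11Z)-heptadeca-8,11-dien-1-yl]-10-iodo-1-oxa-2-azaspiro[4.5]dec-2-ene F5. The pair is separated by preparative chromatography on a chiral stationary phase, and the route is rejoined at 8. This replaces asymmetric catalysis by resolution, with at most half the material carried on.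

- **Step 2.** The risks are α- versus γ-acylation of the dienediolate, proton transfer to the product, and drift of the alkene into conjugation during decarboxylation. Fallback: setting out from 1 and 4, the benzylic dianion of 1 (LiN(i-Pr)2, 2 equiv per acid) is acylated with 4 to give (11Z,14Z)-2-(3-methoxyphenyl)-3-oxoicosa-11,14-dienoic acid F1, which loses CO2 on acidification to the aryl ketone (10Z,13Z)-1-(3-methoxyphenyl)nonadeca-10,13-dien-2-one F2. Birch reduction (Li, NH3, t-BuOH) then reduces both the ring and the ketone to (10Z,13Z)-1-(5-methoxycyclohexa-1,4-dien-1-yl)nonadeca-10,13-dien-2-ol F3. Glycol exchange (pyridinium p-toluenesulfonate) gives (10Z,13Z)-1-(1,4-dioxaspiro[4.5]dec-7-en-7-yl)nonadeca-10,13-dien-2-ol F4, and Dess–Martin periodinane with NaHCO3 oxidises this to the β,γ-unsaturated ketone, rejoining the route at 6.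

- **Step 7.** The enone may be attacked by the low-valent molybdenum, and the hot product can dehydrate to a phenol. Fallback: setting out from 11, Luche reduction (NaBH4, CeCl3·7H2O, MeOH, −40 °C) hides the enone as the allylic alcohol (5S)-3-[(8Z,11Z)-heptadeca-8,11-dien-1-yl]-1-oxa-2-azaspiro[4.5]deca-2,8-dien-7-ol F6 (both C7 epimers). Mo(CO)6 in wet MeCN then cleaves the N–O bond to the imine (10Z,13Z)-1-[(1S)-1,5-dihydroxycyclohex-3-en-1-yl]nonadeca-10,13-dien-2-imine F7, which hydrolyses to (10Z,13Z)-1-[(1R)-1,5-dihydroxycyclohex-3-en-1-yl]nonadeca-10,13-dien-2-one F8 (the descriptor changes by priority only). MnO2 in CH2Cl2 at rt oxidises only the allylic secondary alcohol and returns the route at 13.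

**Further compounds**

F1 | step 2 | (11Z,14Z)-2-(3-methoxyphenyl)-3-oxoicosa-11,14-dienoic acid | CCCCC/C=C\C/C=C\CCCCCCCC(=O)C(C(=O)O)c1cccc(OC)c1
F2 | step 2 | (10Z,13Z)-1-(3-methoxyphenyl)nonadeca-10,13-dien-2-one | CCCCC/C=C\C/C=C\CCCCCCCC(=O)Cc1cccc(OC)c1
F3 | step 2 | (10Z,13Z)-1-(5-methoxycyclohexa-1,4-dien-1-yl)nonadeca-10,13-dien-2-ol | CCCCC/C=C\C/C=C\CCCCCCCC(O)CC1=CCC=C(OC)C1
F4 | step 2 | (10Z,13Z)-1-(1,4-dioxaspiro[4.5]dec-7-en-7-yl)nonadeca-10,13-dien-2-ol | CCCCC/C=C\C/C=C\CCCCCCCC(O)CC1=CCCC2(C1)OCCO2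
F5 | step 4 | (5R,10R)-7,7-(ethylenedioxy)-3-[(8Z,11Z)-heptadeca-8,11-dien-1-yl]-10-iodo-1-oxa-2-azaspiro[4.5]dec-2-ene | CCCCC/C=C\C/C=C\CCCCCCCC1=NO[C@@]2(C1)[C@H](I)CCC3(C2)OCCO3
F6 | step 7 | (5S)-3-[(8Z,11Z)-heptadeca-8,11-dien-1-yl]-1-oxa-2-azaspiro[4.5]deca-2,8-dien-7-ol | CCCCC/C=C\C/C=C\CCCCCCCC1=NO[C@]2(C1)CC=CC(O)C2
F7 | step 7 | (10Z,13Z)-1-[(1S)-1,5-dihydroxycyclohex-3-en-1-yl]nonadeca-10,13-dien-2-imine | CCCCC/C=C\C/C=C\CCCCCCCC(=N)C[C@@]1(O)CC=CC(O)C1
F8 | step 7 | (10Z,13Z)-1-[(1R)-1,5-dihydroxycyclohex-3-en-1-yl]nonadeca-10,13-dien-2-one | CCCCC/C=C\C/C=C\CCCCCCCC(=O)C[C@@]1(O)CC=CC(O)C1
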